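**Plan**

- Retrosynthesis: the acetate is cut last. The seven-membered lactone (ring atoms O1, C2 carbonyl, C3 bearing the 4-methylpent-3-enyl chain, C4 =CH, C5, C6, C7 quaternary; C1′ is the carbinol carbon on C7) is cut at C2–C3 and at C4–C5 in one stroke. This leaves a five-membered lactone (O1, C2, C5, C6, C7) and an E-alkenyl iodide that supplies C4, C3 and the chain. The small lactone is then cut at O1–C7 (epoxide opening) and C5–C6 (malonate alkylation).
- Forward: geranyl acetate is oxidised at C8, joined to di-tert-butyl malonate, epoxidised and closed to the γ-lactone. The lactone is expanded by two carbons to the oxepinone, the helper ester on C5 is removed and the acetate is put back.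
- Stereochemistry: one Shi epoxidation sets both centres. Lactonisation inverts the tertiary carbon C7 (to S) and retains the carbinol carbon C1′ (R). The C3=C4 geometry is fixed by the ring.
- Enabling feature: in the five-membered lactone the acyl carbon C2 sits on C5, which also carries a tert-butyl ester and, after alkenylation, the C4=C3 unit. The C1′ hydroxyl on the carbon next to C7 can reach C2, so C2 can leave C5 as a cyclic carbonate and return at C3.

Key step: step 9

Assumption: the D-fructose-derived Shi ketone is taken to attack the E-trisubstituted 6,7-alkene of 5 in the same facial sense as in its standard (R,R)-selective cases; if the opposite sense were found, the enantiomeric ketone would be used.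

**Route**

Step 1
Reactants: 1 geranyl acetate, (2E)-3,7-dimethylocta-2,6-dien-1-yl acetate
Product: 2 (2E,6E)-8-hydroxy-3,7-dimethylocta-2,6-dien-1-yl acetate
Conditions: SeO2 (0.1 eq), salicylic acid (0.1 eq), t-BuOOH (3 eq), CH2Cl2, rt
Reagents that add atoms: tert-butyl hydroperoxide, CC(C)(C)OO; selenium dioxide (oxygen carrier), O=[Se]=O
Why: Sharpless SeO2/t-BuOOH allylic oxidation (ene reaction, then [2,3]-sigmatropic shift) should oxidise the E-methyl group of the electron-richer distal alkene, the 2,3-alkene being deactivated by the allylic acetate.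

Step 2
Reactants: 2 (2E,6E)-8-hydroxy-3,7-dimethylocta-2,6-dien-1-yl acetate
Product: 3 (2E,6E)-8-bromo-3,7-dimethylocta-2,6-dien-1-yl acetate
Conditions: CBr4, PPh3, CH2Cl2, 0 °C
Reagents that add atoms: carbon tetrabromide, BrC(Br)(Br)Br
Why: Appel bromination of a primary allylic alcohol should proceed by SN2 at 0 °C without allylic transposition or loss of alkene geometry.

Step 3
Reactants: 3 (2E,6E)-8-bromo-3,7-dimethylocta-2,6-dien-1-yl acetate; 4 di-tert-butyl malonate
Product: 5 di-tert-butyl 2-[(2E,6E)-8-acetoxy-2,6-dimethylocta-2,6-dien-1-yl]propanedioate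
Conditions: NaH, 4 (2 eq), THF–DMF, 0 °C to rt
Reagents that add atoms: none
Why: Malonic ester alkylation (SN2 at the primary allylic bromide) forms the C5–C6 bond; excess soft sodium malonate should suppress dialkylation and leave the acetate alone.

Step 4
Reactants: 5 di-tert-butyl 2-[(2E,6E)-8-acetoxy-2,6-dimethylocta-2,6-dien-1-yl]propanedioate
Product: 6 di-tert-butyl 2-{[(2R,3R)-3-[(3E)-5-acetoxy-3-methylpent-3-en-1-yl]-2-methyloxiran-2-yl]methyl}propanedioate
Conditions: D-fructose-derived Shi ketone (0.3 eq), 2KHSO5·KHSO4·K2SO4, K2CO3, Bu4NHSO4, aq. Na2B4O7 buffer, MeCN–CH2(OMe)2, 0 °C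
Reagents that add atoms: potassium peroxymonosulfate, [K+].[O-]OS(=O)(=O)O
Why: Shi asymmetric epoxidation (chiral dioxirane, spiro transition state) should give the (R,R)-epoxide of the E-trisubstituted alkene and so set both stereocentres, while the alkene next to the acetate is deactivated.

Step 5
Reactants: 6 di-tert-butyl 2-{[(2R,3R)-3-[(3E)-5-acetoxy-3-methylpent-3-en-1-yl]-2-methyloxiran-2-yl]methyl}propanedioate
Product: 7 tert-butyl (5S)-5-[(1R,4E)-6-acetoxy-1-hydroxy-4-methylhex-4-en-1-yl]-5-methyl-2-oxooxolane-3-carboxylate (both C3 epimers)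
Conditions: camphorsulfonic acid (0.1 eq), CH2Cl2, 0 °C to rt
Reagents that add atoms: none
Why: Acid-catalysed 5-exo-tet epoxide opening by a tert-butyl ester carbonyl (ester participation, loss of 2-methylpropene) forms O1–C7 with inversion at the tertiary carbon (C7 becomes S) and retention at C1′ (R); the new ester-bearing centre is formed as a mixture and is removed later.

Step 6
Reactants: 7 tert-butyl (5S)-5-[(1R,4E)-6-acetoxy-1-hydroxy-4-methylhex-4-en-1-yl]-5-methyl-2-oxooxolane-3-carboxylate
Product: 8 tert-butyl (5S)-5-[(1R,4E)-1,6-dihydroxy-4-methylhex-4-en-1-yl]-5-methyl-2-oxooxolane-3-carboxylate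
Conditions: Candida antarctica lipase B (immobilised), n-BuOH (5 eq), t-BuOMe, 35 °C
Reagents that add atoms: none
Why: Lipase-catalysed transesterification removes the primary allylic acetate under neutral conditions, which is needed because an allylic acetate would ionise with zerovalent palladium and the malonate-type enolate in step 9; the lactone and the tert-butyl ester are not lipase substrates.

Step 7
Reactants: 9 5-bromo-2-methylpent-2-ene; 10 lithium acetylide–ethylenediamine complex
Product: 11 6-methylhept-5-en-1-yne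
Conditions: DMSO, 10 °C to rt
Reagents that add atoms: none
Why: SN2 alkylation of lithium acetylide by a primary bromide gives the terminal enyne.

Step 8
Reactants: 11 6-methylhept-5-en-1-yne
Product: 13 (1E)-1-iodo-6-methylhepta-1,5-diene, via alkenylzirconocene 12 (not isolated)
Conditions: Cp2Zr(H)Cl (1.2 eq), THF, rt; then I2, 0 °C
Reagents that add atoms: iodine, II
Why: Schwartz hydrozirconation adds syn to the terminal alkyne (zirconium at the terminal carbon, the trisubstituted alkene untouched) and iodinolysis with retention gives the E-alkenyl iodide.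

Step 9
Reactants: 8 tert-butyl (5S)-5-[(1R,4E)-1,6-dihydroxy-4-methylhex-4-en-1-yl]-5-methyl-2-oxooxolane-3-carboxylate; 13 (1E)-1-iodo-6-methylhepta-1,5-diene
Product: 16 tert-butyl (7S)-7-[(1R,4E)-1,6-dihydroxy-4-methylhex-4-en-1-yl]-7-methyl-3-(4-methylpent-3-en-1-yl)-2-oxo-2,5,6,7-tetrahydrooxepine-5-carboxylate (C5 epimers), via alkenyl lactone 14 (not isolated), via carbonate dienolate 15 (not isolated)
Conditions: KOt-Bu (1.1 eq), THF, 0 °C; Pd2(dba)3 (2.5 mol %), t-Bu3P·HBF4 (6 mol %), 13 (1.2 eq), 45 °C; then KOt-Bu (2.2 eq), 0 to 40 °C; aq. NH4Cl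
Reagents that add atoms: none
Why: Proposed new method: stage one is a zerovalent-palladium α-alkenylation of the stabilised enolate of 8 (oxidative addition of 13, enolate transfer, reductive elimination; closest known type: Pd-catalysed α-arylation and α-alkenylation of malonates and of α-substituted lactones), which makes the C4–C5 bond and gives 14; only the malonate-type C–H is deprotonated at this stage, so C- and not O-alkenylation is expected. Stage two is a base-triggered 1,3-acyl shift: the C1′ alkoxide adds to the lactone carbonyl C2 and the C2–C5 bond breaks (retro-Claisen cleavage, as known for alkyl(1-alkenyl)malonates under alkoxide) to give the five-membered carbonate 15 and an ester dienolate spread over C5, C4 and C3. The dienolate terminus C3 then attacks the carbonate carbonyl in a 7-exo-trig acyl substitution that forms the C2–C3 bond and the seven-membered ring and sets the C1′ alkoxide free again; the closest known types are the abnormal Michael 1,3-ester shift and aryne insertion into the C–C bond of malonates, but an alkenyl dienolate and a lactone acyl group have not been used in this way. Return of the acyl group to C5 only regenerates 14, whereas the ring-expanded lactone is deprotonated at C3 (between the lactone carbonyl and the unsaturated ester) and so is drained from the equilibria, which is what should secure γ- over α-acylation; the tert-butyl group shields the helper ester from the alkoxide. No stereocentre of the target is created (C7 and C1′ are not touched, the C5 ester epimers and the C3=C4/C4=C5 double-bond isomers converge in step 10), and the ring alkene can only be Z.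

Step 10
Reactants: 16 tert-butyl (7S)-7-[(1R,4E)-1,6-dihydroxy-4-methylhex-4-en-1-yl]-7-methyl-3-(4-methylpent-3-en-1-yl)-2-oxo-2,5,6,7-tetrahydrooxepine-5-carboxylate
Product: 20 (7S)-7-[(1R,4E)-1,6-dihydroxy-4-methylhex-4-en-1-yl]-7-methyl-3-(4-methylpent-3-en-1-yl)-6,7-dihydrooxepin-2(5H)-one, via tris(trimethylsilyl) derivative 17 (not isolated), via carboxylic acid 18 (not isolated), via deconjugated lactone 19 (not isolated)
Conditions: TMSOTf (4 eq), 2,6-lutidine (6 eq), CH2Cl2, 0 °C; then MeOH–pyridine, 60 °C; then DBU (0.2 eq), rt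
Reagents that add atoms: none
Why: Silyl triflate-mediated cleavage of the tert-butyl ester (lutidine-buffered, hydroxyls masked meanwhile as silyl ethers), methanolysis, decarboxylation of the vinylogous malonic half-ester and base-mediated isomerisation should return the double bond to C3=C4, because the C2–C5 dienolate can be protonated only at ring carbons C3 or C5; the C5 stereocentre disappears.

Step 11
Reactants: 20 (7S)-7-[(1R,4E)-1,6-dihydroxy-4-methylhex-4-en-1-yl]-7-methyl-3-(4-methylpent-3-en-1-yl)-6,7-dihydrooxepin-2(5H)-one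
Product: 21 (2E,6R)-6-hydroxy-3-methyl-6-[(2S)-2-methyl-6-(4-methylpent-3-en-1-yl)-7-oxo-2,3,4,7-tetrahydrooxepin-2-yl]hex-2-en-1-yl acetate
Conditions: Ac2O (1.1 eq), pyridine, CH2Cl2, −20 °C
Reagents that add atoms: acetic anhydride, CC(=O)OC(C)=O
Why: Acylation should be selective for the primary allylic alcohol over the secondary hydroxyl, which is hindered by the adjacent quaternary C7.

**Compound list**

1 | geranyl acetate, (2E)-3,7-dimethylocta-2,6-dien-1-yl acetate | CC(=O)OC/C=C(\C)CCC=C(C)C | starting material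
2 | (2E,6E)-8-hydroxy-3,7-dimethylocta-2,6-dien-1-yl acetate | CC(=O)OC/C=C(\C)CC/C=C(\C)CO | intermediate
3 | (2E,6E)-8-bromo-3,7-dimethylocta-2,6-dien-1-yl acetate | CC(=O)OC/C=C(\C)CC/C=C(\C)CBr | intermediate
4 | di-tert-butyl malonate | CC(C)(C)OC(=O)CC(=O)OC(C)(C)C | starting material
5 | di-tert-butyl 2-[(2E,6E)-8-acetoxy-2,6-dimethylocta-2,6-dien-1-yl]propanedioate | CC(=O)OC/C=C(\C)CC/C=C(\C)CC(C(=O)OC(C)(C)C)C(=O)OC(C)(C)C | intermediate
6 | di-tert-butyl 2-{[(2R,3R)-3-[(3E)-5-acetoxy-3-methylpent-3-en-1-yl]-2-methyloxiran-2-yl]methyl}propanedioate | CC(=O)OC/C=C(\C)CC[C@H]1O[C@]1(C)CC(C(=O)OC(C)(C)C)C(=O)OC(C)(C)C | intermediate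
7 | tert-butyl (5S)-5-[(1R,4E)-6-acetoxy-1-hydroxy-4-methylhex-4-en-1-yl]-5-methyl-2-oxooxolane-3-carboxylate | CC(=O)OC/C=C(\C)CC[C@@H](O)[C@]1(C)CC(C(=O)OC(C)(C)C)C(=O)O1 | intermediate
8 | tert-butyl (5S)-5-[(1R,4E)-1,6-dihydroxy-4-methylhex-4-en-1-yl]-5-methyl-2-oxooxolane-3-carboxylate | OC/C=C(\C)CC[C@@H](O)[C@]1(C)CC(C(=O)OC(C)(C)C)C(=O)O1 | intermediate
9 | 5-bromo-2-methylpent-2-ene | CC(C)=CCCBr | starting material
10 | lithium acetylide–ethylenediamine complex | [Li+].[C-]#C.NCCN | starting material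
11 | 6-methylhept-5-en-1-yne | CC(C)=CCCC#C | intermediate
12 | [(1E)-6-methylhepta-1,5-dien-1-yl]zirconocene chloride, Cp2Zr(Cl)(CH=CHCH2CH2CH=CMe2) | CC(C)=CCC/C=C/[Zr](Cl)(C1C=CC=C1)C1C=CC=C1 | intermediate
13 | (1E)-1-iodo-6-methylhepta-1,5-diene | CC(C)=CCC/C=C/I | intermediate
14 | tert-butyl (5S)-5-[(1R,4E)-1,6-dihydroxy-4-methylhex-4-en-1-yl]-5-methyl-3-[(1E)-6-methylhepta-1,5-dien-1-yl]-2-oxooxolane-3-carboxylate | OC/C=C(\C)CC[C@@H](O)[C@]1(C)CC(/C=C/CCC=C(C)C)(C(=O)OC(C)(C)C)C(=O)O1 | intermediate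
15 | dipotassium salt (ester dienolate and primary alkoxide) of tert-butyl 2-({(4S,5R)-5-[(3E)-5-hydroxy-3-methylpent-3-en-1-yl]-4-methyl-2-oxo-1,3-dioxolan-4-yl}methyl)-8-methylnona-3,7-dienoate | [K+].[K+].[O-]C/C=C(\C)CC[C@H]1OC(=O)O[C@@]1(C)CC(/C=C/CCC=C(C)C)=C([O-])OC(C)(C)C | intermediate
16 | tert-butyl (7S)-7-[(1R,4E)-1,6-dihydroxy-4-methylhex-4-en-1-yl]-7-methyl-3-(4-methylpent-3-en-1-yl)-2-oxo-2,5,6,7-tetrahydrooxepine-5-carboxylate | OC/C=C(\C)CC[C@@H](O)[C@]1(C)CC(C(=O)OC(C)(C)C)C=C(CCC=C(C)C)C(=O)O1 | intermediate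
17 | trimethylsilyl (7S)-7-methyl-7-[(1R,4E)-4-methyl-1,6-bis(trimethylsilyloxy)hex-4-en-1-yl]-3-(4-methylpent-3-en-1-yl)-2-oxo-2,5,6,7-tetrahydrooxepine-5-carboxylate | C[Si](C)(C)OC/C=C(\C)CC[C@@H](O[Si](C)(C)C)[C@]1(C)CC(C(=O)O[Si](C)(C)C)C=C(CCC=C(C)C)C(=O)O1 | intermediate
18 | (7S)-7-[(1R,4E)-1,6-dihydroxy-4-methylhex-4-en-1-yl]-7-methyl-3-(4-methylpent-3-en-1-yl)-2-oxo-2,5,6,7-tetrahydrooxepine-5-carboxylic acid | OC/C=C(\C)CC[C@@H](O)[C@]1(C)CC(C(=O)O)C=C(CCC=C(C)C)C(=O)O1 | intermediate
19 | (7S)-7-[(1R,4E)-1,6-dihydroxy-4-methylhex-4-en-1-yl]-7-methyl-3-(4-methylpent-3-en-1-yl)-6,7-dihydrooxepin-2(3H)-one | OC/C=C(\C)CC[C@@H](O)[C@]1(C)CC=CC(CCC=C(C)C)C(=O)O1 | intermediate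
20 | (7S)-7-[(1R,4E)-1,6-dihydroxy-4-methylhex-4-en-1-yl]-7-methyl-3-(4-methylpent-3-en-1-yl)-6,7-dihydrooxepin-2(5H)-one | OC/C=C(\C)CC[C@@H](O)[C@]1(C)CCC=C(CCC=C(C)C)C(=O)O1 | intermediate
21 | (2E,6R)-6-hydroxy-3-methyl-6-[(2S)-2-methyl-6-(4-methylpent-3-en-1-yl)-7-oxo-2,3,4,7-tetrahydrooxepin-2-yl]hex-2-en-1-yl acetate | CC(=O)OC/C=C(\C)CC[C@@H](O)[C@]1(C)CCC=C(CCC=C(C)C)C(=O)O1 | target

**Step count and risks**

Total step count: 11. Longest linear sequence: 9 steps (steps 1 to 6 and 9 to 11).

Step 9 (new method). What may go wrong: alkenylation on oxygen or a second alkenylation in the palladium stage; quenching of the dienolate, or its re-acylation only at C5, so that the acyl shift stalls; transfer of the acyl group to the secondary oxygen. Fallback, by known chemistry that closes the ring at C3=C4 and O1–C2 instead. It sets out from 8. Both hydroxyls are silylated and the helper ester is removed in one operation (TESOTf, 2,6-lutidine; mild aqueous work-up; warming to decarboxylate) to give (5S)-5-methyl-5-[(1R,4E)-4-methyl-1,6-bis(triethylsilyloxy)hex-4-en-1-yl]oxolan-2-one F1. Reduction with i-Bu2AlH at −78 °C gives the lactol, (5S)-5-methyl-5-[(1R,4E)-4-methyl-1,6-bis(triethylsilyloxy)hex-4-en-1-yl]oxolan-2-ol F2. Separately, methyl bis(2,2,2-trifluoroethyl)phosphonoacetate is alkylated with 9 (NaH, DMF) to give methyl 2-[bis(2,2,2-trifluoroethoxy)phosphoryl]-6-methylhept-5-enoate F3. Still–Gennari olefination of F2 with F3 (KN(SiMe3)2, 18-crown-6, THF, −78 °C) should give the Z-ester, methyl (2Z,6S,7R,10E)-6-hydroxy-6,10-dimethyl-2-(4-methylpent-3-en-1-yl)-7,12-bis(triethylsilyloxy)dodeca-2,10-dienoate F4. Its tertiary alkoxide is closed onto the cis ester (catalytic NaH, toluene, 60 °C) to give (7S)-7-methyl-7-[(1R,4E)-4-methyl-1,6-bis(triethylsilyloxy)hex-4-en-1-yl]-3-(4-methylpent-3-en-1-yl)-6,7-dihydrooxepin-2(5H)-one F5. HF·pyridine then frees the diol, and the route is rejoined at 20, before step 11.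

Step 4. What may go wrong: poor facial selectivity on this substrate, epoxidation of the second alkene, or oxidation at the malonate C–H under the basic oxidising conditions. Fallback: it sets out from 2. Sharpless asymmetric epoxidation of the allylic alcohol (Ti(Oi-Pr)4, D-(−)-diethyl tartrate, t-BuOOH, 4 Å sieves, CH2Cl2, −20 °C) touches only that alkene and should give (2E)-5-[(2R,3R)-3-(hydroxymethyl)-3-methyloxiran-2-yl]-3-methylpent-2-en-1-yl acetate F6. Iodination (I2, PPh3, imidazole) gives (2E)-5-[(2R,3S)-3-(iodomethyl)-3-methyloxiran-2-yl]-3-methylpent-2-en-1-yl acetate F7. Alkylation of the sodium salt of 4 with F7 (NaH, DMF, 0 °C) then gives 6, where the route is rejoined at step 5.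

Step 10. What may go wrong: ionisation or cyclisation of the free allylic alcohol and the trisubstituted alkenes under the silyl triflate, or incomplete return of the double bond into conjugation. Fallback: it sets out from 16. The primary hydroxyl is acetylated first (Ac2O, pyridine, −20 °C) to give tert-butyl (7S)-7-[(1R,4E)-6-acetoxy-1-hydroxy-4-methylhex-4-en-1-yl]-7-methyl-3-(4-methylpent-3-en-1-yl)-2-oxo-2,5,6,7-tetrahydrooxepine-5-carboxylate F8. The tert-butyl ester is then cleaved under neutral thermal conditions on silica gel in toluene at 110 °C, where the acid decarboxylates as it forms, and a catalytic amount of DBU completes the isomerisation. This arrives directly at the target 21.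

**Further compounds**

F1 | step 9 | (5S)-5-methyl-5-[(1R,4E)-4-methyl-1,6-bis(triethylsilyloxy)hex-4-en-1-yl]oxolan-2-one | CC[Si](CC)(CC)OC/C=C(\C)CC[C@@H](O[Si](CC)(CC)CC)[C@]1(C)CCC(=O)O1
F2 | step 9 | (5S)-5-methyl-5-[(1R,4E)-4-methyl-1,6-bis(triethylsilyloxy)hex-4-en-1-yl]oxolan-2-ol | CC[Si](CC)(CC)OC/C=C(\C)CC[C@@H](O[Si](CC)(CC)CC)[C@]1(C)CCC(O)O1
F3 | step 9 | methyl 2-[bis(2,2,2-trifluoroethoxy)phosphoryl]-6-methylhept-5-enoate | COC(=O)C(CCC=C(C)C)P(=O)(OCC(F)(F)F)OCC(F)(F)F
F4 | step 9 | methyl (2Z,6S,7R,10E)-6-hydroxy-6,10-dimethyl-2-(4-methylpent-3-en-1-yl)-7,12-bis(triethylsilyloxy)dodeca-2,10-dienoate | CC[Si](CC)(CC)OC/C=C(\C)CC[C@@H](O[Si](CC)(CC)CC)[C@@](C)(O)CC/C=C(/CCC=C(C)C)C(=O)OC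
F5 | step 9 | (7S)-7-methyl-7-[(1R,4E)-4-methyl-1,6-bis(triethylsilyloxy)hex-4-en-1-yl]-3-(4-methylpent-3-en-1-yl)-6,7-dihydrooxepin-2(5H)-one | CC[Si](CC)(CC)OC/C=C(\C)CC[C@@H](O[Si](CC)(CC)CC)[C@]1(C)CCC=C(CCC=C(C)C)C(=O)O1
F6 | step 4 | (2E)-5-[(2R,3R)-3-(hydroxymethyl)-3-methyloxiran-2-yl]-3-methylpent-2-en-1-yl acetate | CC(=O)OC/C=C(\C)CC[C@H]1O[C@]1(C)CO
F7 | step 4 | (2E)-5-[(2R,3S)-3-(iodomethyl)-3-methyloxiran-2-yl]-3-methylpent-2-en-1-yl acetate | CC(=O)OC/C=C(\C)CC[C@H]1O[C@]1(C)CI
F8 | step 10 | tert-butyl (7S)-7-[(1R,4E)-6-acetoxy-1-hydroxy-4-methylhex-4-en-1-yl]-7-methyl-3-(4-methylpent-3-en-1-yl)-2-oxo-2,5,6,7-tetrahydrooxepine-5-carboxylate | CC(=O)OC/C=C(\C)CC[C@@H](O)[C@]1(C)CC(C(=O)OC(C)(C)C)C=C(CCC=C(C)C)C(=O)O1
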